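The 1,2‑dioxane (O1–O2–C3–C4–C5–C6) is disconnected to a cyclobutane C3–C4–C5–C6 whose C3–C6 bond accepts O2. A cobalt‑mediated aerobic ring expansion of a 1‑alkenyl‑2‑methoxycyclobutanol inserts dioxygen in one operation and leaves both peroxide carbons at the acetal level (C6–OH, C3–OMe), so the radical step need set no stereocentre. The only preset ring stereocentre, C4 (desymmetrised 3‑ethylcyclobutanone), then relays C6 and C3 through two axial peroxycarbenium alkylations. The side chain (C10 by catalytic ethylation and Johnson–Claisen transfer; E‑C7=C8 by carboalumination) is joined as an alkenyllithium to the cyclobutanone carbonyl, the future C6.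

Key step: step 12

Numbering (target locants, used for all dioxane intermediates): ring O1–O2–C3–C4–C5–C6; C3 carries CH2CO2H, C4 and C6 carry ethyl, C6 carries the side chain C7=C8(CH3)–C9–C10(Et)–C11=C12–C13–C14. Acetal and carbinol centres that form as mixtures and are destroyed later are left undefined in the SMILES.

The enantiomer of lithium bis(1‑phenylethyl)amide that removes the enantiotopic α‑proton leading to the (R)‑enol ether 13 is used in step 8.

**Side‑chain fragment**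

Step 1
Reactants: 1 (2E)‑pent‑2‑enal
Product: 2 (3R,4E)‑hept‑4‑en‑3‑ol
Conditions: Et2Zn, (+)‑MIB (4 mol %), hexanes–toluene, 0 °C; aq. NH4Cl
Reagents that add atoms: diethylzinc, CC[Zn]CC
Why: Catalytic asymmetric 1,2‑addition of an alkylzinc under amino‑alcohol catalysis should deliver ethyl to the Re face of the aldehyde and set the carbinol centre as R, (+)‑MIB being the mirror image of the catalyst that gives S‑carbinols.

Step 2
Reactants: 2 (3R,4E)‑hept‑4‑en‑3‑ol
Product: 3 ethyl (3R,4E)‑3‑ethylhept‑4‑enoate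
Conditions: MeC(OEt)3 (excess), EtCO2H (cat.), 140 °C, EtOH distilled off
Reagents that add atoms: triethyl orthoacetate, CC(OCC)(OCC)OCC
Why: Johnson–Claisen [3,3]‑sigmatropic rearrangement through a chair transition state with the carbinol ethyl group equatorial should transfer the R carbinol configuration to C10 (R) and form the E‑C11=C12 bond.

Step 3
Reactants: 3 ethyl (3R,4E)‑3‑ethylhept‑4‑enoate
Product: 4 (3R,4E)‑3‑ethylhept‑4‑enal
Conditions: DIBAL‑H, CH2Cl2, −78 °C; Rochelle salt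
Reagents that add atoms: none
Why: Partial hydride reduction of the ester at low temperature should stop at the aluminium hemiacetal and give the aldehyde on work‑up, and the stereocentre is β to the carbonyl and cannot epimerise.

Step 4
Reactants: 4 (3R,4E)‑3‑ethylhept‑4‑enal
Product: 5 (4R,5E)‑4‑ethyloct‑5‑en‑1‑yne
Conditions: Ohira–Bestmann reagent, K2CO3, MeOH, 0 °C to rt
Reagents that add atoms: dimethyl (1‑diazo‑2‑oxopropyl)phosphonate, CC(=O)C(=[N+]=[N-])P(=O)(OC)OC
Why: Seyferth–Gilbert homologation in the Ohira–Bestmann version (olefination to a diazoalkene, loss of N2, 1,2‑hydride shift) should give the terminal alkyne under carbonate conditions that touch neither the alkene nor the stereocentre.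

Step 5
Reactants: 5 (4R,5E)‑4‑ethyloct‑5‑en‑1‑yne
Product: 7 (1E,4R,5E)‑4‑ethyl‑1‑iodo‑2‑methylocta‑1,5‑diene, via alkenyldimethylalane 6 (not isolated)
Conditions: Me3Al, Cp2ZrCl2 (20 mol %), CH2Cl2, 0 °C to rt; then I2, THF, −30 °C
Reagents that add atoms: trimethylaluminium, C[Al](C)C; iodine, II
Why: Zirconium‑catalysed carboalumination (Negishi) adds methyl and aluminium syn across the terminal alkyne with aluminium at the terminus, and iodinolysis with retention should give the E‑iodide while the internal disubstituted alkene stays inert.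

**Cyclobutanone fragment**

Step 6
Reactants: 8 but‑1‑ene; 9 trichloroacetyl chloride
Product: 10 2,2‑dichloro‑3‑ethylcyclobutan‑1‑one (racemic)
Conditions: Zn(Cu), Et2O, excess butene, sealed vessel, 0 °C to rt
Reagents that add atoms: none
Why: Thermal [2+2] cycloaddition of dichloroketene, generated by zinc dechlorination of the acid chloride, should join the carbonyl carbon to the CH2 terminus of the alkene and so place ethyl at C3 of the cyclobutanone.

Step 7
Reactants: 10 2,2‑dichloro‑3‑ethylcyclobutan‑1‑one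
Product: 11 3‑ethylcyclobutan‑1‑one
Conditions: Zn, AcOH, rt to 50 °C
Reagents that add atoms: none
Why: Reductive removal of both α‑chlorines through zinc enolates should give the achiral, prochiral ketone.

Step 8
Reactants: 11 3‑ethylcyclobutan‑1‑one
Product: 13 {[(3R)‑3‑ethylcyclobut‑1‑en‑1‑yl]oxy}trimethylsilane, via lithium enolate 12 (not isolated)
Conditions: the appropriate enantiomer of C2‑symmetric bis(1‑phenylethyl)amine, n‑BuLi, TMSCl (in situ quench), THF, −100 °C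
Reagents that add atoms: chlorotrimethylsilane, C[Si](C)(C)Cl
Why: Enantioselective deprotonation of a prochiral 3‑substituted cyclobutanone by a C2‑symmetric chiral lithium amide with in situ silyl trapping should differentiate the enantiotopic α‑methylenes and fix the ethyl‑bearing carbon (future C4) as R, and any minor enantiomer becomes a separable diastereomer after step 11.

Step 9
Reactants: 13 {[(3R)‑3‑ethylcyclobut‑1‑en‑1‑yl]oxy}trimethylsilane
Product: 16 (2S,3R)‑3‑ethyl‑2‑hydroxycyclobutan‑1‑one, via silyloxy epoxide 14 (not isolated), via 2‑silyloxy ketone 15 (not isolated)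
Conditions: mCPBA, NaHCO3, CH2Cl2, −20 °C; then 1 M HCl, THF, 0 °C
Reagents that add atoms: 3‑chloroperoxybenzoic acid, OOC(=O)c1cccc(Cl)c1
Why: Rubottom oxidation should epoxidise the enol ether anti to the adjacent ethyl group, open the epoxide with 1,4‑silyl shift and release the trans α‑hydroxy ketone on acid work‑up, the new carbinol centre being of no consequence because it is destroyed in step 12.

Step 10
Reactants: 16 (2S,3R)‑3‑ethyl‑2‑hydroxycyclobutan‑1‑one
Product: 17 (2S,3R)‑3‑ethyl‑2‑methoxycyclobutan‑1‑one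
Conditions: MeOTf, 2,6‑di‑tert‑butyl‑4‑methylpyridine, CH2Cl2, 0 °C to rt; aq. NaHCO3
Reagents that add atoms: methyl trifluoromethanesulfonate, COS(=O)(=O)C(F)(F)F
Why: O‑Methylation with a hard methylating agent and a hindered non‑nucleophilic base should avoid base‑induced α‑ketol ring contraction and installs the group that later stabilises the C3 radical and serves as leaving group at C3.

**Union and ring construction**

Step 11
Reactants: 7 (1E,4R,5E)‑4‑ethyl‑1‑iodo‑2‑methylocta‑1,5‑diene; 17 (2S,3R)‑3‑ethyl‑2‑methoxycyclobutan‑1‑one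
Product: 19 (2S,3R)‑3‑ethyl‑1‑[(1E,4R,5E)‑4‑ethyl‑2‑methylocta‑1,5‑dien‑1‑yl]‑2‑methoxycyclobutan‑1‑ol (both C1 epimers), via alkenyllithium 18 (not isolated)
Conditions: t‑BuLi (2 equiv), Et2O, −78 °C; then 17, −78 °C; aq. NH4Cl
Reagents that add atoms: none
Why: Iodine–lithium exchange with retention of alkene geometry followed by 1,2‑addition to the strained cyclobutanone carbonyl should give the tertiary allylic cyclobutanol, whose carbinol configuration is irrelevant because C6 becomes a carbonyl carbon in the next step.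

Step 12
Reactants: 19 (2S,3R)‑3‑ethyl‑1‑[(1E,4R,5E)‑4‑ethyl‑2‑methylocta‑1,5‑dien‑1‑yl]‑2‑methoxycyclobutan‑1‑ol
Product: 21 (4R)‑4‑ethyl‑6‑[(1E,4R,5E)‑4‑ethyl‑2‑methylocta‑1,5‑dien‑1‑yl]‑3‑methoxy‑1,2‑dioxan‑6‑ol (C3/C6 epimers), via hydroperoxy enone 20 (not isolated)
Conditions: Co(acac)2 (20 mol %), O2 (1 atm), 1,2‑dichloroethane, 40 °C
Reagents that add atoms: dioxygen, O=O
Why: Co(II)/O2 should form a cobalt(III) alkoxide that releases the tertiary cyclobutyloxy radical, whose strain‑driven β‑scission of the C6–C3 bond gives the enone (C6=O) and an α‑methoxyalkyl radical at C3 that captures triplet O2 and is reduced by Co(II) to hydroperoxide 20. The closest known reaction type is the Co(acac)2/O2 oxidative ring expansion of cyclobutanols to 1,2‑dioxan‑3‑ols, the four‑ring counterpart of the manganese‑catalysed cyclopropanol to 1,2‑dioxolan‑3‑ol oxidation. The 1,2‑dioxane closes by 6‑exo‑trig addition of the distal peroxide oxygen on C3 to the C6 carbonyl (peroxy‑hemiketalisation), so that the four cyclobutane carbons C3–C6 plus O2 become the six‑membered ring. C3 and C6 arise as epimeric acetal centres without control, which is harmless because both are ionised later, and C4 is never α to a carbonyl and should be carried through unchanged. The step needs cleavage of C6–C3 rather than C6–C5, secured by the methoxy group that makes the C3 radical an α‑alkoxyalkyl radical, and it needs the two alkenes to stay untouched, which is expected because no hydride source is present.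

Step 13
Reactants: 21 (4R)‑4‑ethyl‑6‑[(1E,4R,5E)‑4‑ethyl‑2‑methylocta‑1,5‑dien‑1‑yl]‑3‑methoxy‑1,2‑dioxan‑6‑ol
Product: 22 2‑{(4R,6S)‑4‑ethyl‑6‑[(1E,4R,5E)‑4‑ethyl‑2‑methylocta‑1,5‑dien‑1‑yl]‑3‑methoxy‑1,2‑dioxan‑6‑yl}acetaldehyde (C3 epimers)
Conditions: CH2=CHOSiMe3, TMSOTf (10 mol %), CH2Cl2, −78 °C
Reagents that add atoms: trimethyl(vinyloxy)silane, C=CO[Si](C)(C)C
Why: Lewis‑acid ionisation of the tertiary hemiperketal gives the C6 peroxycarbenium ion, which ionises far more readily than the secondary methyl peroxyacetal at C3, and Mukaiyama‑type axial attack of the enol silane on the half‑chair with the C4 ethyl pseudo‑equatorial should place CH2CHO trans to the C4 ethyl and leave the side chain equatorial (C6 set by 1,3‑induction from C4).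

Step 14
Reactants: 22 2‑{(4R,6S)‑4‑ethyl‑6‑[(1E,4R,5E)‑4‑ethyl‑2‑methylocta‑1,5‑dien‑1‑yl]‑3‑methoxy‑1,2‑dioxan‑6‑yl}acetaldehyde
Product: 23 N'‑(2‑{(4R,6S)‑4‑ethyl‑6‑[(1E,4R,5E)‑4‑ethyl‑2‑methylocta‑1,5‑dien‑1‑yl]‑3‑methoxy‑1,2‑dioxan‑6‑yl}ethylidene)‑4‑methylbenzenesulfonohydrazide
Conditions: TsNHNH2, THF, 0 °C to rt
Reagents that add atoms: 4‑methylbenzenesulfonohydrazide, Cc1ccc(cc1)S(=O)(=O)NN
Why: Neutral condensation of the aldehyde with tosylhydrazide should trap the β‑peroxy aldehyde before β‑elimination can occur and affects no stereocentre.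

Step 15
Reactants: 23 tosylhydrazone of 22
Product: 25 (4R,6R)‑4,6‑diethyl‑6‑[(1E,4R,5E)‑4‑ethyl‑2‑methylocta‑1,5‑dien‑1‑yl]‑3‑methoxy‑1,2‑dioxane (C3 epimers), via N‑boryl hydrazide 24 (not isolated)
Conditions: catecholborane, CHCl3, 0 °C; then NaOAc·3H2O, 60 °C
Reagents that add atoms: none
Why: Caglioti‑type reduction of the tosylhydrazone with catecholborane followed by acetate‑induced loss of sulfinate and N2 should convert CH2CH=N into the axial C6 ethyl group without strong base and below the temperature at which the di‑ and trisubstituted alkenes are hydroborated.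

Step 16
Reactants: 25 (4R,6R)‑4,6‑diethyl‑6‑[(1E,4R,5E)‑4‑ethyl‑2‑methylocta‑1,5‑dien‑1‑yl]‑3‑methoxy‑1,2‑dioxane
Product: 26 methyl 2‑{(3R,4R,6R)‑4,6‑diethyl‑6‑[(1E,4R,5E)‑4‑ethyl‑2‑methylocta‑1,5‑dien‑1‑yl]‑1,2‑dioxan‑3‑yl}acetate
Conditions: CH2=C(OMe)OSiMe2t‑Bu, TMSOTf, CH2Cl2, −78 °C
Reagents that add atoms: tert‑butyl[(1‑methoxyethenyl)oxy]dimethylsilane, C=C(OC)O[Si](C)(C)C(C)(C)C
Why: Ionisation of the methyl peroxyacetal to the C3 peroxycarbenium ion and Mukaiyama‑type capture by the silyl ketene acetal should occur by axial attack on the half‑chair that keeps the C4 ethyl and the C6 side chain pseudo‑equatorial, the axial C6 ethyl shielding the other face, so that CH2CO2Me enters cis to the C4 ethyl and to the side chain (C3 = R).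

Step 17
Reactants: 26 methyl 2‑{(3R,4R,6R)‑4,6‑diethyl‑6‑[(1E,4R,5E)‑4‑ethyl‑2‑methylocta‑1,5‑dien‑1‑yl]‑1,2‑dioxan‑3‑yl}acetate
Product: 27 2‑{(3R,4R,6R)‑4,6‑diethyl‑6‑[(1E,4R,5E)‑4‑ethyl‑2‑methylocta‑1,5‑dien‑1‑yl]‑1,2‑dioxan‑3‑yl}acetic acid (CNP0136940.4)
Conditions: LiOH, THF–H2O, 0 °C to rt; then 1 M HCl to pH 3
Reagents that add atoms: lithium hydroxide, [Li+].[OH-]
Why: Mild saponification (acyl–oxygen cleavage) followed by gentle acidification should give the acid without touching the dialkyl peroxide or any stereocentre.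

**Compound list**

1 | (2E)‑pent‑2‑enal | CC/C=C/C=O | starting material
2 | (3R,4E)‑hept‑4‑en‑3‑ol | CC/C=C/[C@H](O)CC | intermediate
3 | ethyl (3R,4E)‑3‑ethylhept‑4‑enoate | CC/C=C/[C@H](CC)CC(=O)OCC | intermediate
4 | (3R,4E)‑3‑ethylhept‑4‑enal | CC/C=C/[C@H](CC)CC=O | intermediate
5 | (4R,5E)‑4‑ethyloct‑5‑en‑1‑yne | CC/C=C/[C@H](CC)CC#C | intermediate
6 | [(1E,4R,5E)‑4‑ethyl‑2‑methylocta‑1,5‑dien‑1‑yl]dimethylalane | CC/C=C/[C@H](CC)C/C(C)=C/[Al](C)C | intermediate (not isolated)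
7 | (1E,4R,5E)‑4‑ethyl‑1‑iodo‑2‑methylocta‑1,5‑diene | CC/C=C/[C@H](CC)C/C(C)=C/I | intermediate
8 | but‑1‑ene | C=CCC | starting material
9 | trichloroacetyl chloride | ClC(Cl)(Cl)C(Cl)=O | starting material
10 | 2,2‑dichloro‑3‑ethylcyclobutan‑1‑one (racemic) | O=C1CC(CC)C1(Cl)Cl | intermediate
11 | 3‑ethylcyclobutan‑1‑one | O=C1CC(CC)C1 | intermediate
12 | lithium (3R)‑3‑ethylcyclobut‑1‑en‑1‑olate | [Li]OC1=C[C@H](CC)C1 | intermediate (not isolated)
13 | {[(3R)‑3‑ethylcyclobut‑1‑en‑1‑yl]oxy}trimethylsilane | C[Si](C)(C)OC1=C[C@H](CC)C1 | intermediate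
14 | (3R)‑3‑ethyl‑1‑(trimethylsilyloxy)‑5‑oxabicyclo[2.1.0]pentane, oxirane oxygen anti to ethyl | C[Si](C)(C)O[C@@]12C[C@@H](CC)[C@@H]1O2 | intermediate (not isolated)
15 | (2S,3R)‑3‑ethyl‑2‑(trimethylsilyloxy)cyclobutan‑1‑one | O=C1C[C@@H](CC)[C@@H]1O[Si](C)(C)C | intermediate (not isolated)
16 | (2S,3R)‑3‑ethyl‑2‑hydroxycyclobutan‑1‑one | O=C1C[C@@H](CC)[C@@H]1O | intermediate
17 | (2S,3R)‑3‑ethyl‑2‑methoxycyclobutan‑1‑one | O=C1C[C@@H](CC)[C@@H]1OC | intermediate
18 | [(1E,4R,5E)‑4‑ethyl‑2‑methylocta‑1,5‑dien‑1‑yl]lithium | CC/C=C/[C@H](CC)C/C(C)=C/[Li] | intermediate (not isolated)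
19 | (2S,3R)‑3‑ethyl‑1‑[(1E,4R,5E)‑4‑ethyl‑2‑methylocta‑1,5‑dien‑1‑yl]‑2‑methoxycyclobutan‑1‑ol (C1 epimers) | CC/C=C/[C@H](CC)C/C(C)=C/C1(O)C[C@@H](CC)[C@@H]1OC | intermediate
20 | (2R,5E,8R,9E)‑2,8‑diethyl‑1‑hydroperoxy‑1‑methoxy‑6‑methyldodeca‑5,9‑dien‑4‑one (C1 epimers) | CC/C=C/[C@H](CC)C/C(C)=C/C(=O)C[C@@H](CC)C(OC)OO | intermediate (not isolated)
21 | (4R)‑4‑ethyl‑6‑[(1E,4R,5E)‑4‑ethyl‑2‑methylocta‑1,5‑dien‑1‑yl]‑3‑methoxy‑1,2‑dioxan‑6‑ol (C3 and C6 epimers) | CC/C=C/[C@H](CC)C/C(C)=C/C1(O)C[C@@H](CC)C(OC)OO1 | intermediate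
22 | 2‑{(4R,6S)‑4‑ethyl‑6‑[(1E,4R,5E)‑4‑ethyl‑2‑methylocta‑1,5‑dien‑1‑yl]‑3‑methoxy‑1,2‑dioxan‑6‑yl}acetaldehyde (C3 epimers) | CC/C=C/[C@H](CC)C/C(C)=C/[C@@]1(CC=O)C[C@@H](CC)C(OC)OO1 | intermediate
23 | N'‑(2‑{(4R,6S)‑4‑ethyl‑6‑[(1E,4R,5E)‑4‑ethyl‑2‑methylocta‑1,5‑dien‑1‑yl]‑3‑methoxy‑1,2‑dioxan‑6‑yl}ethylidene)‑4‑methylbenzenesulfonohydrazide | CC/C=C/[C@H](CC)C/C(C)=C/[C@@]1(CC=NNS(=O)(=O)c2ccc(C)cc2)C[C@@H](CC)C(OC)OO1 | intermediate
24 | N‑(1,3,2‑benzodioxaborol‑2‑yl)‑N‑(2‑{(4R,6S)‑4‑ethyl‑6‑[(1E,4R,5E)‑4‑ethyl‑2‑methylocta‑1,5‑dien‑1‑yl]‑3‑methoxy‑1,2‑dioxan‑6‑yl}ethyl)‑N'‑tosylhydrazine | CC/C=C/[C@H](CC)C/C(C)=C/[C@@]1(CCN(B2Oc3ccccc3O2)NS(=O)(=O)c2ccc(C)cc2)C[C@@H](CC)C(OC)OO1 | intermediate (not isolated)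
25 | (4R,6R)‑4,6‑diethyl‑6‑[(1E,4R,5E)‑4‑ethyl‑2‑methylocta‑1,5‑dien‑1‑yl]‑3‑methoxy‑1,2‑dioxane (C3 epimers) | CC/C=C/[C@H](CC)C/C(C)=C/[C@@]1(CC)C[C@@H](CC)C(OC)OO1 | intermediate
26 | methyl 2‑{(3R,4R,6R)‑4,6‑diethyl‑6‑[(1E,4R,5E)‑4‑ethyl‑2‑methylocta‑1,5‑dien‑1‑yl]‑1,2‑dioxan‑3‑yl}acetate | CC/C=C/[C@H](CC)C/C(C)=C/[C@@]1(CC)C[C@@H](CC)[C@@H](CC(=O)OC)OO1 | intermediate
27 | 2‑{(3R,4R,6R)‑4,6‑diethyl‑6‑[(1E,4R,5E)‑4‑ethyl‑2‑methylocta‑1,5‑dien‑1‑yl]‑1,2‑dioxan‑3‑yl}acetic acid | CC/C=C/[C@H](CC)C/C(C)=C/[C@@]1(CC)C[C@@H](CC)[C@@H](CC(=O)O)OO1 | target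

Total step count: 17. Longest linear sequence: 12 steps (steps 1–5 then 11–17, or steps 6–10 then 11–17).

**Steps most likely to fail**

Step 12. Cobalt may dehydrate the secondary α‑methoxy hydroperoxide to the methyl ester, or peroxy‑hemiketalisation onto the conjugated ketone may be too slow, so that the peroxide is lost before the ring closes. The fallback sets out from 19 and separates C–C cleavage from peroxide installation. Hypoiodite (alkoxy‑radical) fragmentation of 19 with PhI(OAc)2 and I2 under visible light in CH2Cl2 should cleave the same C6–C3 bond; the C3 radical is oxidised and captured by acetate to give the open‑chain keto acetal (2R,5E,8R,9E)‑2,8‑diethyl‑1‑methoxy‑6‑methyl‑4‑oxododeca‑5,9‑dien‑1‑yl acetate F1. Acid‑catalysed exchange of acetate for hydroperoxide (ethereal H2O2, camphorsulfonic acid, 0 °C) then gives 20, which closes to 21, where the route is rejoined.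

Step 13. The C6 cation is an oxygen‑stabilised allyl cation; if capture by the weakly nucleophilic enol silane is slow, attack at C8, loss of the E geometry by rotation in the cation, or competing ionisation at C3 may intervene. The fallback sets out from 21 and uses the far more nucleophilic silyl ketene acetal CH2=C(OMe)OSiMe2t‑Bu with catalytic TMSOTf at −78 °C to give methyl 2‑{(4R,6S)‑4‑ethyl‑6‑[(1E,4R,5E)‑4‑ethyl‑2‑methylocta‑1,5‑dien‑1‑yl]‑3‑methoxy‑1,2‑dioxan‑6‑yl}acetate F2. Reduction with DIBAL‑H at −78 °C then gives aldehyde 22, where the route is rejoined.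

Step 16. The Lewis acid needed to ionise the methyl peroxyacetal may also heterolyse the tertiary allylic C6–O bond, and axial selectivity may erode under forcing conditions. The fallback sets out from 25 and changes leaving group, nucleophile and end game. Mild hydrolysis (PPTS, acetone–water) should give (4R,6R)‑4,6‑diethyl‑6‑[(1E,4R,5E)‑4‑ethyl‑2‑methylocta‑1,5‑dien‑1‑yl]‑1,2‑dioxan‑3‑ol F3, and acetylation (Ac2O, pyridine) the corresponding 1,2‑dioxan‑3‑yl acetate F4. The acetate ionises with catalytic TMSOTf at −78 °C and is captured axially by trimethyl(vinyloxy)silane to give 2‑{(3R,4R,6R)‑4,6‑diethyl‑6‑[(1E,4R,5E)‑4‑ethyl‑2‑methylocta‑1,5‑dien‑1‑yl]‑1,2‑dioxan‑3‑yl}acetaldehyde F5. Pinnick oxidation (NaClO2, NaH2PO4, 2‑methyl‑2‑butene, t‑BuOH–H2O) then gives 27 directly, where the route is rejoined without the basic hydrolysis.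

Further compounds

F1 | step 12 | (2R,5E,8R,9E)‑2,8‑diethyl‑1‑methoxy‑6‑methyl‑4‑oxododeca‑5,9‑dien‑1‑yl acetate (C1 epimers) | CC/C=C/[C@H](CC)C/C(C)=C/C(=O)C[C@@H](CC)C(OC)OC(C)=O
F2 | step 13 | methyl 2‑{(4R,6S)‑4‑ethyl‑6‑[(1E,4R,5E)‑4‑ethyl‑2‑methylocta‑1,5‑dien‑1‑yl]‑3‑methoxy‑1,2‑dioxan‑6‑yl}acetate (C3 epimers) | CC/C=C/[C@H](CC)C/C(C)=C/[C@@]1(CC(=O)OC)C[C@@H](CC)C(OC)OO1
F3 | step 16 | (4R,6R)‑4,6‑diethyl‑6‑[(1E,4R,5E)‑4‑ethyl‑2‑methylocta‑1,5‑dien‑1‑yl]‑1,2‑dioxan‑3‑ol (C3 epimers) | CC/C=C/[C@H](CC)C/C(C)=C/[C@@]1(CC)C[C@@H](CC)C(O)OO1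
F4 | step 16 | (4R,6R)‑4,6‑diethyl‑6‑[(1E,4R,5E)‑4‑ethyl‑2‑methylocta‑1,5‑dien‑1‑yl]‑1,2‑dioxan‑3‑yl acetate (C3 epimers) | CC/C=C/[C@H](CC)C/C(C)=C/[C@@]1(CC)C[C@@H](CC)C(OC(C)=O)OO1
F5 | step 16 | 2‑{(3R,4R,6R)‑4,6‑diethyl‑6‑[(1E,4R,5E)‑4‑ethyl‑2‑methylocta‑1,5‑dien‑1‑yl]‑1,2‑dioxan‑3‑yl}acetaldehyde | CC/C=C/[C@H](CC)C/C(C)=C/[C@@]1(CC)C[C@@H](CC)[C@@H](CC=O)OO1
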